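**Assumption:** commercial Grignard solutions (vinylMgBr, allylMgCl) and (S)-epichlorohydrin count as purchasable starting materials; all three phenols are carried as TBS ethers.

## Retrosynthetic overview

1. Target 18 ⇐ tris-TBS acetate 17 ⇐ alcohol 16 (desilylation, then acetylation, in reverse).
2. Key late coupling: the C1–C2 bond (numbered from the catechol end) is made by Cu-catalysed opening of (S)-epoxide 15 with the benzylic Grignard from chloride 6. Fragment 15 is a C12 piece carrying the E-styrene and the stereocentre; 6 is the C7 catechol piece.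
3. 15 ⇐ E-selective cross-metathesis of silyloxystyrene 10 with (S)-1,2-epoxy-5-hexene 14; 14 ⇐ (S)-epichlorohydrin + allylMgCl (chiral pool).
4. 6 ⇐ catechol (bromination, silylation, formylation, reduction, chlorination); 10 ⇐ 4-iodophenol.
5. Rings: both arenes are bought. The only ring made is the oxirane of 14 (step 9), which is carried through the metathesis and opened in the key coupling.

## Route

**Step 1**
Reactants: 1 catechol
Product: 2 4-bromobenzene-1,2-diol
Conditions: NBS (1.0 equiv), HBF4·OEt2, MeCN, −30 °C → rt
Reagents that add atoms: N-bromosuccinimide, O=C1CCC(=O)N1Br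
Why: Electrophilic aromatic bromination goes para to one OH (C4), which is electronically favoured and less hindered than C3; low temperature and 1.0 equiv NBS limit dibromination.

**Step 2**
Reactants: 2
Product: 3 4-bromo-1,2-bis(tert-butyldimethylsilyloxy)benzene
Conditions: TBSCl (2.4 equiv), imidazole, DMF, rt
Reagents that add atoms: TBSCl, CC(C)(C)[Si](C)(C)Cl
Why: Standard imidazole-promoted silyl ether formation on both phenols.

**Step 3**
Reactants: 3
Product: 4 3,4-bis(tert-butyldimethylsilyloxy)benzaldehyde
Conditions: n-BuLi, THF, −78 °C; then DMF, −78 → 0 °C; aq. NH4Cl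
Reagents that add atoms: DMF, CN(C)C=O
Why: Br–Li exchange followed by formylation with DMF; the aryllithium has no ortho silyloxy group, so no retro-Brook migration occurs.

**Step 4**
Reactants: 4
Product: 5 [3,4-bis(tert-butyldimethylsilyloxy)phenyl]methanol
Conditions: NaBH4, THF/MeOH, 0 °C, 30 min
Reagents that add atoms: none
Why: Borohydride reduction of the aldehyde; aryl TBS ethers survive the short, cold reaction.

**Step 5**
Reactants: 5
Product: 6 3,4-bis(tert-butyldimethylsilyloxy)benzyl chloride
Conditions: PPh3, NCS, CH2Cl2, 0 °C → rt; rapid silica filtration, use promptly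
Reagents that add atoms: N-chlorosuccinimide, O=C1CCC(=O)N1Cl
Why: Appel-type chlorination (SN2 on the alkoxyphosphonium at a primary benzylic carbon) under neutral conditions that leave the silyl ethers intact.

**Step 6**
Reactants: 7 4-iodophenol
Product: 8 tert-butyl(4-iodophenoxy)dimethylsilane
Conditions: TBSCl, imidazole, CH2Cl2, rt
Reagents that add atoms: TBSCl, CC(C)(C)[Si](C)(C)Cl
Why: Silyl protection of the phenol.

**Step 7**
Reactants: 8; 9 vinylmagnesium bromide
Product: 10 tert-butyldimethyl(4-vinylphenoxy)silane
Conditions: 9 + ZnCl2 (THF, 0 °C), then 8, Pd(PPh3)4 (3 mol%), THF, rt → 45 °C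
Reagents that add atoms: none (the vinyl group comes from 9)
Why: Negishi cross-coupling of the aryl iodide with in-situ vinylzinc; these neutral conditions do not touch the aryl silyl ether.

**Step 8**
Reactants: 11 (S)-epichlorohydrin; 12 allylmagnesium chloride
Product: 13 (S)-1-chlorohex-5-en-2-ol
Conditions: CuI (5 mol%), THF, −40 → −20 °C; aq. NH4Cl
Reagents that add atoms: none (the allyl group comes from 12)
Why: Cu-catalysed Grignard opening at the unsubstituted oxirane CH2; the C–O stereocentre is not touched, so the chiral-pool (S) centre is carried over.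

**Step 9**
Reactants: 13
Product: 14 (S)-2-(but-3-en-1-yl)oxirane, i.e. (S)-1,2-epoxy-5-hexene
Conditions: powdered NaOH, Et2O, rt; distil
Reagents that add atoms: none
Why: Intramolecular Williamson closure (alkoxide displaces the primary chloride); the stereocentre is not the reacting carbon, so (S) is retained.

**Step 10**
Reactants: 10 (2 equiv); 14
Product: 15 (S)-tert-butyldimethyl{4-[(E)-4-(oxiran-2-yl)but-1-en-1-yl]phenoxy}silane
Conditions: Grubbs II (3 mol%), CH2Cl2, 40 °C, Ar sweep; chromatography removes the stilbene homodimer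
Reagents that add atoms: none
Why: Olefin cross-metathesis of a styrene with a terminal alkene, driven by ethylene loss, gives the thermodynamic E-styrene; epoxide and silyl ether are inert to the Ru carbene.

**Step 11 (key fragment coupling)**
Reactants: 6 (1.8 equiv); 15
Product: 16 (3S,6E)-1-[3,4-bis(tert-butyldimethylsilyloxy)phenyl]-7-[4-(tert-butyldimethylsilyloxy)phenyl]hept-6-en-3-ol
Conditions: (i) 6, Mg (3 equiv, I2-activated), 2-MeTHF, 0 °C, slow addition; (ii) 15, CuI (10 mol%), THF, −40 → 0 °C; aq. NH4Cl
Reagents that add atoms: none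
Why: Cu(I)-catalysed SN2 opening of the terminal epoxide by the benzylic Grignard at the CH2 terminus; the carbinol C–O bond is untouched and the CIP ranking is unchanged, so (S)-15 gives the (3S)-alcohol.

**Step 12**
Reactants: 16
Product: 17 (3S,6E)-1-[3,4-bis(tert-butyldimethylsilyloxy)phenyl]-7-[4-(tert-butyldimethylsilyloxy)phenyl]hept-6-en-3-yl acetate
Conditions: Ac2O, pyridine, DMAP (cat.), CH2Cl2, 0 °C → rt
Reagents that add atoms: acetic anhydride, CC(=O)OC(C)=O
Why: DMAP-catalysed O-acylation of the secondary alcohol; only the O–H bond reacts, so configuration is retained.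

**Step 13**
Reactants: 17
Product: 18 (3S,6E)-1-(3,4-dihydroxyphenyl)-7-(4-hydroxyphenyl)hept-6-en-3-yl acetate (target)
Conditions: TBAF/AcOH (1:1, 3.5 equiv), THF, 0 °C, Ar, 30 min; pH 6 work-up
Reagents that add atoms: none
Why: Fluoride-mediated desilylation cleaves aryl silyl ethers rapidly; the acetic acid buffer keeps the phenoxides protonated, so the alkyl acetate, the E-alkene and the stereocentre are unaffected and the catechol is not oxidised.

## Compound list

1 | catechol | Oc1ccccc1O | starting material
2 | 4-bromobenzene-1,2-diol | Oc1ccc(Br)cc1O | intermediate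
3 | 4-bromo-1,2-bis(tert-butyldimethylsilyloxy)benzene | CC(C)(C)[Si](C)(C)Oc1ccc(Br)cc1O[Si](C)(C)C(C)(C)C | intermediate
4 | 3,4-bis(tert-butyldimethylsilyloxy)benzaldehyde | CC(C)(C)[Si](C)(C)Oc1ccc(C=O)cc1O[Si](C)(C)C(C)(C)C | intermediate
5 | [3,4-bis(tert-butyldimethylsilyloxy)phenyl]methanol | CC(C)(C)[Si](C)(C)Oc1ccc(CO)cc1O[Si](C)(C)C(C)(C)C | intermediate
6 | 3,4-bis(tert-butyldimethylsilyloxy)benzyl chloride | CC(C)(C)[Si](C)(C)Oc1ccc(CCl)cc1O[Si](C)(C)C(C)(C)C | intermediate
7 | 4-iodophenol | Oc1ccc(I)cc1 | starting material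
8 | tert-butyl(4-iodophenoxy)dimethylsilane | CC(C)(C)[Si](C)(C)Oc1ccc(I)cc1 | intermediate
9 | vinylmagnesium bromide | C=C[Mg]Br | starting material
10 | tert-butyldimethyl(4-vinylphenoxy)silane | CC(C)(C)[Si](C)(C)Oc1ccc(C=C)cc1 | intermediate
11 | (S)-epichlorohydrin | ClC[C@@H]1CO1 | starting material
12 | allylmagnesium chloride | C=CC[Mg]Cl | starting material
13 | (S)-1-chlorohex-5-en-2-ol | C=CCC[C@H](O)CCl | intermediate
14 | (S)-2-(but-3-en-1-yl)oxirane | C=CCC[C@H]1CO1 | intermediate
15 | (S)-tert-butyldimethyl{4-[(E)-4-(oxiran-2-yl)but-1-en-1-yl]phenoxy}silane | CC(C)(C)[Si](C)(C)Oc1ccc(/C=C/CC[C@H]2CO2)cc1 | intermediate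
16 | (3S,6E)-1-[3,4-bis(TBSO)phenyl]-7-[4-(TBSO)phenyl]hept-6-en-3-ol | O[C@@H](CC/C=C/c1ccc(O[Si](C)(C)C(C)(C)C)cc1)CCc1ccc(O[Si](C)(C)C(C)(C)C)c(O[Si](C)(C)C(C)(C)C)c1 | intermediate
17 | (3S,6E)-1-[3,4-bis(TBSO)phenyl]-7-[4-(TBSO)phenyl]hept-6-en-3-yl acetate | CC(=O)O[C@@H](CC/C=C/c1ccc(O[Si](C)(C)C(C)(C)C)cc1)CCc1ccc(O[Si](C)(C)C(C)(C)C)c(O[Si](C)(C)C(C)(C)C)c1 | intermediate
18 | (3S,6E)-1-(3,4-dihydroxyphenyl)-7-(4-hydroxyphenyl)hept-6-en-3-yl acetate | CC(=O)O[C@@H](CC/C=C/c1ccc(O)cc1)CCc1ccc(O)c(O)c1 | target

## Summary

**Total steps:** 13.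
**Longest linear sequence:** 8 (steps 1–5, then 11–13, from catechol). The 4-iodophenol and epichlorohydrin branches are each 6 steps to the target.

**Steps most likely to fail, with fallbacks**

1. **Step 11** — the electron-rich benzylic chloride may undergo Wurtz dimerisation during Grignard formation, and the epoxide may be opened sluggishly or by chloride. Fallback: make the aryl–CH2 bond instead of the CH2–CH2 bond. Convert 15 to the one-carbon-homologated allylic alcohol with dimethylsulfonium methylide (Me3SI/n-BuLi) and acetylate it. Then hydroborate the terminal vinyl group selectively with 9-BBN and run a B-alkyl Suzuki–Miyaura coupling with aryl bromide 3 (PdCl2(dppf), K3PO4). This gives 17 directly and bypasses steps 3–5.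

2. **Step 10** — cross-metathesis may give stilbene homodimer, incomplete conversion or E/Z mixtures. Fallback: build the styrene by Julia–Kocienski olefination. Ozonolyse 14 (O3, then PPh3) to (S)-3-(oxiran-2-yl)propanal and condense it with the 1-phenyltetrazol-5-yl sulfone of 4-(TBSO)benzyl alcohol (KHMDS, DME, −60 °C) to give 15 E-selectively.

3. **Step 13** — risks are partial acetate loss or transfer and catechol oxidation during triple desilylation. Fallback: change the protecting-group endgame. Desilylate 16 fully (TBAF), peracetylate to the tetraacetate (Ac2O, pyridine), then cleave only the three aryl acetates by mild aminolysis (NH4OAc, aq. MeOH, rt). Aryl esters react much faster than the secondary alkyl acetate.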